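**Retrosynthetic overview**

1. The target is a tetramer (units A, B, C, D from the top). After global hydrogenolysis it is cut at the B(C4)–C(C8) bond into an A–B block (thioether at C4 of B) and a C–D block.
2. A–B block: the C4 cation of a bromine-capped catechin is taken up at C6 of a C8-brominated 4-thio-epicatechin. Units A, B and D keep the rings of (+)-catechin and (−)-epicatechin.
3. C–D block: the pyran ring of unit C is carried as a trans-2-aryl-2,3-dihydrobenzofuran-3-carbaldehyde. Its O-benzyl oxocarbenium ion undergoes a 1,2-shift of C2 (ring expansion, five to six members) to the unit C C4 cation, which C8 of unit D traps.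
4. Enabling feature: in unit C the ring oxygen O1 (on C8a) and the oxygens on C5 and C7 all lie ortho or para to C4a, so a cation at C4 of the pyran ring is a stabilised benzylic cation. C3 of that ring can therefore start as an exocyclic formyl carbon on the carbon that becomes C4.
5. Ring order: the dihydrobenzofuran of unit C is closed by rhodium-carbene C–H insertion into one of two homotopic 3,4-bis(benzyloxy)benzyl ether arms (sets C2), then expanded to the pyran (sets C3 and C4). No other ring is built.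

Key step: step 9

Assumption: the enantiomer of the chiral dirhodium catalyst in step 4 is taken to be the one that gives the (2S) benzylic centre, and the C4 epimer drawn for the 4-alkoxy and 4-thio intermediates is immaterial because C4 is ionised when they are used.

**Route**

Step 1
Reactants: 1 1,3,5-triacetoxybenzene; 2 3,4-bis(benzyloxy)benzyl chloride
Product: 3 1,3,5-tris{[3,4-bis(benzyloxy)benzyl]oxy}benzene
Conditions: 2 (3.3 equiv in all), NaH (7 equiv), H2O (3 equiv, added slowly), DMF, 0 °C → rt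
Reagents that add atoms: 3,4-bis(benzyloxy)benzyl chloride (the two further equivalents of 2), ClCc1ccc(OCc2ccccc2)c(OCc2ccccc2)c1
Why: Threefold Williamson etherification that takes up one molecule of 2 per phenoxide, three in all, in which hydroxide made in the flask from NaH and water unmasks the phenoxides one at a time, which should keep the phloroglucinol core from C-alkylation.

Step 2
Reactants: 3 1,3,5-tris{[3,4-bis(benzyloxy)benzyl]oxy}benzene
Product: 4 2-iodo-1,3,5-tris{[3,4-bis(benzyloxy)benzyl]oxy}benzene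
Conditions: NIS (1.0 equiv), CH2Cl2, −20 °C, dark
Reagents that add atoms: N-iodosuccinimide, O=C1CCC(=O)N1I
Why: Electrophilic aromatic iodination; the phloroglucinol triether ring is far more nucleophilic than the rings of the benzyl arms and its three free positions are equivalent, so one equivalent of NIS should give a single mono-iodide.

Step 3
Reactants: 4 2-iodo-1,3,5-tris{[3,4-bis(benzyloxy)benzyl]oxy}benzene
Product: 5 ethyl 2-diazo-2-(2,4,6-tris{[3,4-bis(benzyloxy)benzyl]oxy}phenyl)acetate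
Conditions: ethyl diazoacetate, Pd(PPh3)4 (5 mol %), Ag2CO3 (0.5 equiv), Et3N, toluene, rt
Reagents that add atoms: ethyl diazoacetate, CCOC(=O)C=[N+]=[N-]
Why: Palladium-catalysed cross-coupling of an aryl iodide with the acidic C–H of ethyl diazoacetate (oxidative addition, transfer of the silver diazoacetate, reductive elimination) should install the diazo ester with the diazo group intact.

Step 4
Reactants: 5 ethyl 2-diazo-2-(2,4,6-tris{[3,4-bis(benzyloxy)benzyl]oxy}phenyl)acetate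
Product: 6 ethyl (2S,3R)-cis-2-[3,4-bis(benzyloxy)phenyl]-4,6-bis{[3,4-bis(benzyloxy)benzyl]oxy}-2,3-dihydrobenzofuran-3-carboxylate
Conditions: Rh2(PTTL)4 [dirhodium tetrakis(N-phthaloyl-tert-leucinate)] (1 mol %; the enantiomer that gives (2S,3R)-6), toluene, −60 °C
Reagents that add atoms: none
Why: Intramolecular 1,5 C–H insertion of the dirhodium carbene into the benzylic ether C–H bond closes the dihydrobenzofuran; the two ortho arms are homotopic, the concerted insertion gives the cis-2,3 isomer, and the chiral carboxylate ligands set the absolute configuration (2S,3R).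

Step 5
Reactants: 6 ethyl (2S,3R)-cis-2-[3,4-bis(benzyloxy)phenyl]-4,6-bis{[3,4-bis(benzyloxy)benzyl]oxy}-2,3-dihydrobenzofuran-3-carboxylate
Product: 7 ethyl (2S,3S)-trans-2-[3,4-bis(benzyloxy)phenyl]-4,6-bis{[3,4-bis(benzyloxy)benzyl]oxy}-2,3-dihydrobenzofuran-3-carboxylate
Conditions: NaOEt (cat.), EtOH–THF, rt
Reagents that add atoms: none
Why: Base-mediated epimerisation through the ester enolate at C3 should give the thermodynamically preferred trans isomer, while C2, which has no acidic hydrogen, is untouched.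

Step 6
Reactants: 7 ethyl (2S,3S)-trans-2-[3,4-bis(benzyloxy)phenyl]-4,6-bis{[3,4-bis(benzyloxy)benzyl]oxy}-2,3-dihydrobenzofuran-3-carboxylate
Product: 8 (2S,3S)-trans-2-[3,4-bis(benzyloxy)phenyl]-4,6-bis{[3,4-bis(benzyloxy)benzyl]oxy}-2,3-dihydrobenzofuran-3-carbaldehyde
Conditions: iBu2AlH (1.1 equiv), CH2Cl2, −78 °C; aq. potassium sodium tartrate work-up
Reagents that add atoms: none
Why: Partial ester reduction by iBu2AlH through the tetrahedral aluminate that is stable at low temperature; C3 should stay trans because that is the thermodynamic arrangement.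

Step 7
Reactants: 9 (−)-epicatechin
Product: 10 5,7,3',4'-tetra-O-benzylepicatechin
Conditions: BnBr, K2CO3, DMF, rt
Reagents that add atoms: benzyl bromide, BrCc1ccccc1
Why: Williamson etherification of the four phenols under weak base, which leaves the secondary alcohol and the stereocentres untouched.

Step 8
Reactants: 10 5,7,3',4'-tetra-O-benzylepicatechin
Product: 11 3,5,7,3',4'-penta-O-benzylepicatechin
Conditions: NaH, BnBr, nBu4NI (cat.), DMF, 0 °C → rt
Reagents that add atoms: benzyl bromide, BrCc1ccccc1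
Why: Williamson etherification of the secondary alcohol after deprotonation with NaH, so that 11 carries no free hydroxyl that could enter the oxocarbenium chemistry of step 9.

Step 9
Reactants: 8 (2S,3S)-trans-2-[3,4-bis(benzyloxy)phenyl]-4,6-bis{[3,4-bis(benzyloxy)benzyl]oxy}-2,3-dihydrobenzofuran-3-carbaldehyde; 11 3,5,7,3',4'-penta-O-benzylepicatechin
Product: 15 3,3',4'-tri-O-benzyl-5,7-bis-O-[3,4-bis(benzyloxy)benzyl]epicatechin-(4β→8)-3,5,7,3',4'-penta-O-benzylepicatechin, via O-benzyl oxocarbenium ion 12 (not isolated), via flavan-4-yl cation 13 (not isolated), via 4-benzyloxyflavan 14 (not isolated)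
Conditions: BnOTMS (2.2 equiv), TMSOTf (20 mol %), 4 Å MS, CH2Cl2, −78 °C; then 11 (3 equiv), −78 → −30 °C; Et3N quench
Reagents that add atoms: benzyloxytrimethylsilane, C[Si](C)(C)OCc1ccccc1
Why: Proposed new method: TMSOTf and BnOTMS turn the formyl group of 8 into the O-benzyl oxocarbenium ion 12 (the ionisation behind silyl triflate acetalisation and three-component Hosomi–Sakurai reactions), and the ring bond C2–C3 of the dihydrobenzofuran, whose migrating carbon C2 carries O1 and the 3,4-bis(benzyloxy)phenyl group, shifts to the oxocarbenium carbon to give the 5,7,8a-trioxygenated benzylic cation 13, which rests as the 4-benzyl ether 14 until 11 is added and attacks it through C8 (Friedel–Crafts, the bond-forming event of classical procyanidin couplings). The closest known reaction type is the semipinacol ring contraction of chroman-3-ol-4-yl cations (from 2H-chromene oxides or flavan-3,4-diol derivatives) to 2,3-dihydrobenzofuran-3-carbaldehydes, run here in the reverse sense, which should be favourable because the O-benzyl oxocarbenium ion cannot collapse to a neutral carbonyl while the cation formed is stabilised by three oxygen donors and by release of five-ring strain; it also parallels Wagner–Meerwein ring expansions of 1-indanylmethyl cations. The pyran ring is closed by a 1,2-alkyl shift, that is, ring expansion of the five-membered oxygen heterocycle by insertion of the former formyl carbon between C2 and the benzylic carbon, not by attack of a tethered nucleophile. The migrating C2 keeps its configuration (2S in 8 corresponds to 2R in the flavan), C3 is set by the rotamer of 12 that holds the benzyloxy group antiperiplanar to O1 and away from ring A, so that the trans dihydrobenzofuran maps onto the 2,3-cis flavan, and C4 is set by attack of 11 anti to the pseudoaxial 3-benzyloxy group (3,4-trans, 4β) as in epicatechin C4 couplings. The step needs alkyl rather than hydride migration or proton loss from 12 (secured by the doubly stabilised migrating carbon, by the stabilised cation formed, and by adding the nucleophile only after ring expansion so that it cannot add to the aldehyde carbon) and C8 rather than C6 attack of 11 (the usual preference of benzylated flavan-3-ols, helped by the excess of 11).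

Step 10
Reactants: 16 (+)-catechin
Product: 17 5,7,3',4'-tetra-O-benzylcatechin
Conditions: BnBr, K2CO3, DMF, rt
Reagents that add atoms: benzyl bromide, BrCc1ccccc1
Why: Williamson etherification of the four phenols under weak base, as in step 7.

Step 11
Reactants: 17 5,7,3',4'-tetra-O-benzylcatechin
Product: 18 4β-(2-ethoxyethoxy)-5,7,3',4'-tetra-O-benzylcatechin
Conditions: DDQ, 2-ethoxyethanol, CH2Cl2, rt
Reagents that add atoms: 2-ethoxyethanol, CCOCCO
Why: Benzylic oxidation by DDQ (hydride abstraction to the C4 cation stabilised by ring A) and capture by the alcohol installs a C4 leaving group for hard Lewis acids; the new C4 centre is erased again in step 16.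

Step 12
Reactants: 18 4β-(2-ethoxyethoxy)-5,7,3',4'-tetra-O-benzylcatechin
Product: 19 6,8-dibromo-4β-(2-ethoxyethoxy)-5,7,3',4'-tetra-O-benzylcatechin
Conditions: NBS (2.1 equiv), CH2Cl2, −20 °C → rt
Reagents that add atoms: N-bromosuccinimide, O=C1CCC(=O)N1Br
Why: Electrophilic aromatic bromination of both free positions of ring A (C8 first, then C6) caps the electrophile so that it cannot act as the nucleophile in step 16.

Step 13
Reactants: 10 5,7,3',4'-tetra-O-benzylepicatechin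
Product: 20 8-bromo-5,7,3',4'-tetra-O-benzylepicatechin
Conditions: NBS (1.0 equiv), CH2Cl2, −78 → −20 °C
Reagents that add atoms: N-bromosuccinimide, O=C1CCC(=O)N1Br
Why: Electrophilic aromatic bromination should go to the more nucleophilic and less hindered C8, which blocks this position so that the later Friedel–Crafts alkylation must occur at C6.

Step 14
Reactants: 20 8-bromo-5,7,3',4'-tetra-O-benzylepicatechin
Product: 21 8-bromo-4β-(2-ethoxyethoxy)-5,7,3',4'-tetra-O-benzylepicatechin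
Conditions: DDQ, 2-ethoxyethanol, CH2Cl2, rt
Reagents that add atoms: 2-ethoxyethanol, CCOCCO
Why: DDQ benzylic oxidation as in step 11, the alcohol entering anti to the axial 3-hydroxyl (4β).

Step 15
Reactants: 21 8-bromo-4β-(2-ethoxyethoxy)-5,7,3',4'-tetra-O-benzylepicatechin
Product: 22 8-bromo-4β-(2,6-dimethylphenylthio)-5,7,3',4'-tetra-O-benzylepicatechin
Conditions: 2,6-dimethylbenzenethiol, BF3·OEt2 (cat.), CH2Cl2, −78 → −40 °C
Reagents that add atoms: 2,6-dimethylbenzenethiol, Cc1cccc(C)c1S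
Why: Lewis acid-mediated SN1 exchange of the 4-alkoxy group for the arylthio group (attack anti to the 3-hydroxyl) gives a C4 leaving group that should survive hard Lewis acids and answer only to thiophilic activation.

Step 16
Reactants: 19 6,8-dibromo-4β-(2-ethoxyethoxy)-5,7,3',4'-tetra-O-benzylcatechin; 22 8-bromo-4β-(2,6-dimethylphenylthio)-5,7,3',4'-tetra-O-benzylepicatechin
Product: 23 [6,8-dibromo-5,7,3',4'-tetra-O-benzylcatechin]-(4α→6)-[8-bromo-4β-(2,6-dimethylphenylthio)-5,7,3',4'-tetra-O-benzylepicatechin]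
Conditions: 22 (3 equiv), BF3·OEt2 (cat.), 4 Å MS, CH2Cl2, −78 → −30 °C
Reagents that add atoms: none
Why: Friedel–Crafts alkylation in which BF3 ionises only the 4-alkoxy group of 19, the cation is taken up at C6 of 22 because C8 is brominated, and attack anti to the 3-hydroxyl of the 2,3-trans unit sets the 3,4-trans (4α) bond.

Step 17
Reactants: 23 [6,8-dibromo-5,7,3',4'-tetra-O-benzylcatechin]-(4α→6)-[8-bromo-4β-(2,6-dimethylphenylthio)-5,7,3',4'-tetra-O-benzylepicatechin]; 15 3,3',4'-tri-O-benzyl-5,7-bis-O-[3,4-bis(benzyloxy)benzyl]epicatechin-(4β→8)-3,5,7,3',4'-penta-O-benzylepicatechin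
Product: 24 fully protected tetramer
Conditions: 15 (2 equiv), AgBF4, 4 Å MS, THF, 0 °C; aq. NaHCO3 work-up
Reagents that add atoms: none
Why: Thiophilic activation of the thioether by AgBF4 gives the unit B C4 cation, which should be attacked anti to the axial 3-hydroxyl (3,4-trans, 4β) by C8 of the upper unit of 15, the most nucleophilic free arene position (Friedel–Crafts).

Step 18
Reactants: 24 fully protected tetramer
Product: 25 CNP0228086.1
Conditions: H2 (1 atm), Pd(OH)2/C, Et3N, THF–MeOH–H2O, rt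
Reagents that add atoms: none
Why: Hydrogenolysis of all benzyl-type ethers with hydrodebromination of the three aryl bromides in one operation; Et3N buffers the HBr so that the acid-labile interflavan bonds and the stereocentres should survive.

**Compound list**

1 | 1,3,5-triacetoxybenzene | CC(=O)Oc1cc(OC(C)=O)cc(OC(C)=O)c1 | starting material
2 | 3,4-bis(benzyloxy)benzyl chloride | ClCc1ccc(OCc2ccccc2)c(OCc2ccccc2)c1 | starting material
3 | 1,3,5-tris{[3,4-bis(benzyloxy)benzyl]oxy}benzene | c1(OCc8ccc(OCc9ccccc9)c(OCc9ccccc9)c8)cc(OCc8ccc(OCc9ccccc9)c(OCc9ccccc9)c8)cc(OCc8ccc(OCc9ccccc9)c(OCc9ccccc9)c8)c1 | intermediate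
4 | 2-iodo-1,3,5-tris{[3,4-bis(benzyloxy)benzyl]oxy}benzene | Ic1c(OCc8ccc(OCc9ccccc9)c(OCc9ccccc9)c8)cc(OCc8ccc(OCc9ccccc9)c(OCc9ccccc9)c8)cc1OCc8ccc(OCc9ccccc9)c(OCc9ccccc9)c8 | intermediate
5 | ethyl 2-diazo-2-(2,4,6-tris{[3,4-bis(benzyloxy)benzyl]oxy}phenyl)acetate | CCOC(=O)C(=[N+]=[N-])c1c(OCc8ccc(OCc9ccccc9)c(OCc9ccccc9)c8)cc(OCc8ccc(OCc9ccccc9)c(OCc9ccccc9)c8)cc1OCc8ccc(OCc9ccccc9)c(OCc9ccccc9)c8 | intermediate
6 | ethyl (2S,3R)-cis-2-[3,4-bis(benzyloxy)phenyl]-4,6-bis{[3,4-bis(benzyloxy)benzyl]oxy}-2,3-dihydrobenzofuran-3-carboxylate | c1(OCc8ccc(OCc9ccccc9)c(OCc9ccccc9)c8)cc(OCc8ccc(OCc9ccccc9)c(OCc9ccccc9)c8)c2c(c1)O[C@H](c7ccc(OCc9ccccc9)c(OCc9ccccc9)c7)[C@@H]2C(=O)OCC | intermediate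
7 | ethyl (2S,3S)-trans-2-[3,4-bis(benzyloxy)phenyl]-4,6-bis{[3,4-bis(benzyloxy)benzyl]oxy}-2,3-dihydrobenzofuran-3-carboxylate | c1(OCc8ccc(OCc9ccccc9)c(OCc9ccccc9)c8)cc(OCc8ccc(OCc9ccccc9)c(OCc9ccccc9)c8)c2c(c1)O[C@H](c7ccc(OCc9ccccc9)c(OCc9ccccc9)c7)[C@H]2C(=O)OCC | intermediate
8 | (2S,3S)-trans-2-[3,4-bis(benzyloxy)phenyl]-4,6-bis{[3,4-bis(benzyloxy)benzyl]oxy}-2,3-dihydrobenzofuran-3-carbaldehyde | c1(OCc8ccc(OCc9ccccc9)c(OCc9ccccc9)c8)cc(OCc8ccc(OCc9ccccc9)c(OCc9ccccc9)c8)c2c(c1)O[C@H](c7ccc(OCc9ccccc9)c(OCc9ccccc9)c7)[C@H]2C=O | intermediate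
9 | (−)-epicatechin | O[C@@H]1Cc2c(O)cc(O)cc2O[C@@H]1c1ccc(O)c(O)c1 | starting material
10 | 5,7,3',4'-tetra-O-benzylepicatechin | c1c(OCc9ccccc9)cc(OCc9ccccc9)c2c1O[C@H](c7ccc(OCc9ccccc9)c(OCc9ccccc9)c7)[C@H](O)C2 | intermediate
11 | 3,5,7,3',4'-penta-O-benzylepicatechin | c1c(OCc9ccccc9)cc(OCc9ccccc9)c2c1O[C@H](c7ccc(OCc9ccccc9)c(OCc9ccccc9)c7)[C@H](OCc9ccccc9)C2 | intermediate
12 | O-benzyl oxocarbenium ion of aldehyde 8, (2S,3S)-trans | c1(OCc8ccc(OCc9ccccc9)c(OCc9ccccc9)c8)cc(OCc8ccc(OCc9ccccc9)c(OCc9ccccc9)c8)c2c(c1)O[C@H](c7ccc(OCc9ccccc9)c(OCc9ccccc9)c7)[C@H]2C=[O+]Cc9ccccc9 | intermediate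
13 | C4 cation of 3,3',4'-tri-O-benzyl-5,7-bis-O-[3,4-bis(benzyloxy)benzyl]epicatechin (2,3-cis flavan-4-yl cation) | c1c(OCc8ccc(OCc9ccccc9)c(OCc9ccccc9)c8)cc(OCc8ccc(OCc9ccccc9)c(OCc9ccccc9)c8)c2c1O[C@H](c7ccc(OCc9ccccc9)c(OCc9ccccc9)c7)[C@H](OCc9ccccc9)[CH+]2 | intermediate
14 | 4β-benzyloxy-3,3',4'-tri-O-benzyl-5,7-bis-O-[3,4-bis(benzyloxy)benzyl]epicatechin | c1c(OCc8ccc(OCc9ccccc9)c(OCc9ccccc9)c8)cc(OCc8ccc(OCc9ccccc9)c(OCc9ccccc9)c8)c2c1O[C@H](c7ccc(OCc9ccccc9)c(OCc9ccccc9)c7)[C@H](OCc9ccccc9)[C@H]2OCc9ccccc9 | intermediate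
15 | 3,3',4'-tri-O-benzyl-5,7-bis-O-[3,4-bis(benzyloxy)benzyl]epicatechin-(4β→8)-3,5,7,3',4'-penta-O-benzylepicatechin | c1c(OCc8ccc(OCc9ccccc9)c(OCc9ccccc9)c8)cc(OCc8ccc(OCc9ccccc9)c(OCc9ccccc9)c8)c2c1O[C@H](c7ccc(OCc9ccccc9)c(OCc9ccccc9)c7)[C@H](OCc9ccccc9)[C@H]2c3c(OCc9ccccc9)cc(OCc9ccccc9)c4c3O[C@H](c7ccc(OCc9ccccc9)c(OCc9ccccc9)c7)[C@H](OCc9ccccc9)C4 | intermediate
16 | (+)-catechin | O[C@H]1Cc2c(O)cc(O)cc2O[C@@H]1c1ccc(O)c(O)c1 | starting material
17 | 5,7,3',4'-tetra-O-benzylcatechin | c1c(OCc9ccccc9)cc(OCc9ccccc9)c2c1O[C@H](c7ccc(OCc9ccccc9)c(OCc9ccccc9)c7)[C@@H](O)C2 | intermediate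
18 | 4β-(2-ethoxyethoxy)-5,7,3',4'-tetra-O-benzylcatechin (3,4-cis) | c1c(OCc9ccccc9)cc(OCc9ccccc9)c2c1O[C@H](c7ccc(OCc9ccccc9)c(OCc9ccccc9)c7)[C@@H](O)[C@H]2OCCOCC | intermediate
19 | 6,8-dibromo-4β-(2-ethoxyethoxy)-5,7,3',4'-tetra-O-benzylcatechin | Brc1c(OCc9ccccc9)c(Br)c(OCc9ccccc9)c2c1O[C@H](c7ccc(OCc9ccccc9)c(OCc9ccccc9)c7)[C@@H](O)[C@H]2OCCOCC | intermediate
20 | 8-bromo-5,7,3',4'-tetra-O-benzylepicatechin | Brc1c(OCc9ccccc9)cc(OCc9ccccc9)c2c1O[C@H](c7ccc(OCc9ccccc9)c(OCc9ccccc9)c7)[C@H](O)C2 | intermediate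
21 | 8-bromo-4β-(2-ethoxyethoxy)-5,7,3',4'-tetra-O-benzylepicatechin (3,4-trans) | Brc1c(OCc9ccccc9)cc(OCc9ccccc9)c2c1O[C@H](c7ccc(OCc9ccccc9)c(OCc9ccccc9)c7)[C@H](O)[C@H]2OCCOCC | intermediate
22 | 8-bromo-4β-(2,6-dimethylphenylthio)-5,7,3',4'-tetra-O-benzylepicatechin (3,4-trans) | Brc1c(OCc9ccccc9)cc(OCc9ccccc9)c2c1O[C@H](c7ccc(OCc9ccccc9)c(OCc9ccccc9)c7)[C@H](O)[C@H]2Sc5c(C)cccc5C | intermediate
23 | [6,8-dibromo-5,7,3',4'-tetra-O-benzylcatechin]-(4α→6)-[8-bromo-4β-(2,6-dimethylphenylthio)-5,7,3',4'-tetra-O-benzylepicatechin] | c1(OCc9ccccc9)c(Br)c(OCc9ccccc9)c2c(c1Br)O[C@H](c7ccc(OCc9ccccc9)c(OCc9ccccc9)c7)[C@@H](O)[C@@H]2c3c(OCc9ccccc9)c(Br)c4c(c3OCc9ccccc9)[C@H](Sc5c(C)cccc5C)[C@@H](O)[C@@H](c7ccc(OCc9ccccc9)c(OCc9ccccc9)c7)O4 | intermediate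
24 | fully protected tetramer | c1(OCc9ccccc9)c(Br)c(OCc9ccccc9)c2c(c1Br)O[C@H](c7ccc(OCc9ccccc9)c(OCc9ccccc9)c7)[C@@H](O)[C@@H]2c3c(OCc9ccccc9)c(Br)c4c(c3OCc9ccccc9)[C@H](c5c(OCc8ccc(OCc9ccccc9)c(OCc9ccccc9)c8)cc(OCc8ccc(OCc9ccccc9)c(OCc9ccccc9)c8)c6c5O[C@H](c7ccc(OCc9ccccc9)c(OCc9ccccc9)c7)[C@H](OCc9ccccc9)[C@H]6c5c(OCc9ccccc9)cc(OCc9ccccc9)c6c5O[C@H](c7ccc(OCc9ccccc9)c(OCc9ccccc9)c7)[C@H](OCc9ccccc9)C6)[C@@H](O)[C@@H](c7ccc(OCc9ccccc9)c(OCc9ccccc9)c7)O4 | intermediate
25 | CNP0228086.1 | Oc1cc(O)c2c(c1)O[C@H](c1ccc(O)c(O)c1)[C@@H](O)[C@@H]2c1c(O)cc2c(c1O)[C@H](c1c(O)cc(O)c3c1O[C@H](c1ccc(O)c(O)c1)[C@H](O)[C@H]3c1c(O)cc(O)c3c1O[C@H](c1ccc(O)c(O)c1)[C@H](O)C3)[C@@H](O)[C@@H](c1ccc(O)c(O)c1)O2 | target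

**Step count and risks**

Total step count: 18. Longest linear sequence: 9 steps (steps 1–6, 9, 17, 18).

Steps most likely to fail: step 9, step 17, step 3.

Step 9 (proposed method). Three things may go wrong. Hydride migration or proton loss from the oxocarbenium ion may outrun the alkyl shift and drain the material into the aromatic benzofuran. The C2–C3 bond may ionise fully and reclose with loss of the C2 configuration. The rotamer control at C3 may be poor. The fallback uses known chemistry and takes unit C from the chiral pool; it sets out from 11. DDQ oxidation of 11 in the presence of 2-ethoxyethanol gives 4β-(2-ethoxyethoxy)-3,5,7,3',4'-penta-O-benzylepicatechin F1. TMSOTf-catalysed Friedel–Crafts coupling of F1 with excess 11 gives 3,5,7,3',4'-penta-O-benzylepicatechin-(4β→8)-3,5,7,3',4'-penta-O-benzylepicatechin F2. F2 takes the place of 15 in the AgBF4 coupling with 23 and gives the all-benzyl protected tetramer F3, which differs from 24 only in carrying benzyl ethers on O5 and O7 of unit C. Hydrogenolysis under the conditions of step 18 comes back to the route at 25.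

Step 17. The cation from 23 may attack a C6 position of either unit of 15 (loss of regiocontrol), or the coupling of two dimeric blocks may stall for steric reasons. The fallback extends the chain one unit at a time; it sets out from 8. Step 9 is stopped before 11 is added and the 4-benzyl ether 14 is isolated. AgBF4 activation of 23 in the presence of 14 and 2,6-di-tert-butyl-4-methylpyridine alkylates C8 of this monomer, which has no competing lower unit, and gives the A–B–C trimer that keeps the 4β-benzyloxy group on unit C F4. TMSOTf then ionises that benzyloxy group in the presence of excess 11, and the coupling comes back to the route at 24.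

Step 3. Oxidative addition and transfer of the diazoacetate at the doubly ortho-substituted iodide may be too slow, so that the diazo ester dimerises instead of coupling. The fallback builds the diazo group from a ketone; it sets out from 4. Iodine–magnesium exchange with iPrMgCl·LiCl and acylation with diethyl oxalate give ethyl 2-oxo-2-(2,4,6-tris{[3,4-bis(benzyloxy)benzyl]oxy}phenyl)acetate F5. Condensation with tosylhydrazine gives the N-tosylhydrazone of this keto ester F6. Bamford–Stevens elimination with DBU comes back to the route at 5.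

**Further compounds**

F1 | step 9 | 4β-(2-ethoxyethoxy)-3,5,7,3',4'-penta-O-benzylepicatechin | c1c(OCc9ccccc9)cc(OCc9ccccc9)c2c1O[C@H](c7ccc(OCc9ccccc9)c(OCc9ccccc9)c7)[C@H](OCc9ccccc9)[C@H]2OCCOCC
F2 | step 9 | 3,5,7,3',4'-penta-O-benzylepicatechin-(4β→8)-3,5,7,3',4'-penta-O-benzylepicatechin | c1c(OCc9ccccc9)cc(OCc9ccccc9)c2c1O[C@H](c7ccc(OCc9ccccc9)c(OCc9ccccc9)c7)[C@H](OCc9ccccc9)[C@H]2c3c(OCc9ccccc9)cc(OCc9ccccc9)c4c3O[C@H](c7ccc(OCc9ccccc9)c(OCc9ccccc9)c7)[C@H](OCc9ccccc9)C4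
F3 | step 9 | all-benzyl protected tetramer | c1(OCc9ccccc9)c(Br)c(OCc9ccccc9)c2c(c1Br)O[C@H](c7ccc(OCc9ccccc9)c(OCc9ccccc9)c7)[C@@H](O)[C@@H]2c3c(OCc9ccccc9)c(Br)c4c(c3OCc9ccccc9)[C@H](c5c(OCc9ccccc9)cc(OCc9ccccc9)c6c5O[C@H](c7ccc(OCc9ccccc9)c(OCc9ccccc9)c7)[C@H](OCc9ccccc9)[C@H]6c5c(OCc9ccccc9)cc(OCc9ccccc9)c6c5O[C@H](c7ccc(OCc9ccccc9)c(OCc9ccccc9)c7)[C@H](OCc9ccccc9)C6)[C@@H](O)[C@@H](c7ccc(OCc9ccccc9)c(OCc9ccccc9)c7)O4
F4 | step 17 | [6,8-dibromo-5,7,3',4'-tetra-O-benzylcatechin]-(4α→6)-[8-bromo-5,7,3',4'-tetra-O-benzylepicatechin]-(4β→8)-[4β-benzyloxy-3,3',4'-tri-O-benzyl-5,7-bis-O-(3,4-bis(benzyloxy)benzyl)epicatechin] | c1(OCc9ccccc9)c(Br)c(OCc9ccccc9)c2c(c1Br)O[C@H](c7ccc(OCc9ccccc9)c(OCc9ccccc9)c7)[C@@H](O)[C@@H]2c3c(OCc9ccccc9)c(Br)c4c(c3OCc9ccccc9)[C@H](c5c(OCc8ccc(OCc9ccccc9)c(OCc9ccccc9)c8)cc(OCc8ccc(OCc9ccccc9)c(OCc9ccccc9)c8)c6c5O[C@H](c7ccc(OCc9ccccc9)c(OCc9ccccc9)c7)[C@H](OCc9ccccc9)[C@H]6OCc9ccccc9)[C@@H](O)[C@@H](c7ccc(OCc9ccccc9)c(OCc9ccccc9)c7)O4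
F5 | step 3 | ethyl 2-oxo-2-(2,4,6-tris{[3,4-bis(benzyloxy)benzyl]oxy}phenyl)acetate | CCOC(=O)C(=O)c1c(OCc8ccc(OCc9ccccc9)c(OCc9ccccc9)c8)cc(OCc8ccc(OCc9ccccc9)c(OCc9ccccc9)c8)cc1OCc8ccc(OCc9ccccc9)c(OCc9ccccc9)c8
F6 | step 3 | ethyl 2-(2-tosylhydrazinylidene)-2-(2,4,6-tris{[3,4-bis(benzyloxy)benzyl]oxy}phenyl)acetate | CCOC(=O)C(=NNS(=O)(=O)c5ccc(C)cc5)c1c(OCc8ccc(OCc9ccccc9)c(OCc9ccccc9)c8)cc(OCc8ccc(OCc9ccccc9)c(OCc9ccccc9)c8)cc1OCc8ccc(OCc9ccccc9)c(OCc9ccccc9)c8
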